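The leftover came first. At 47 h the south-east run, where the catalyst couples starting material with coupling partner to give target, had turned 59.3% of its starting material into target. By subtraction, 60.5% of the coupling partner's own charge remained, yet the share gained per hour over the last interval, 0.00258 h⁻¹, was far lower than the 0.0514 h⁻¹ of the first interval.

| flask | starting material | coupling partner | catalyst | target | time |
|---|---|---|---|---|---|
| south-east | 0.300 M | 0.450 M | 0.00600 M |  |  |
| north-west | 0.600 M | 0.450 M | 0.00600 M |  |  |
| west | 0.300 M | 0.230 M | 0.00600 M |  |  |
| north | 0.300 M | 0.450 M | 0.0120 M |  |  |
| east | 0.300 M | 0.450 M | 0.00600 M | 0.0900 M | 47 h |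

| south-east run: time / h | south-east run: [target] / M | north-west run: time / h | north-west run: [target] / M | west run: time / h | west run: [target] / M | north run: time / h | north run: [target] / M |
|---|---|---|---|---|---|---|---|
| 1.9 | 0.0293 | 1.9 | 0.0515 | 1.9 | 0.0143 | 1.9 | 0.0478 |
| 3.2 | 0.0459 | 3.2 | 0.0810 | 3.2 | 0.0248 | 3.2 | 0.0736 |
| 5.5 | 0.0714 | 5.5 | 0.1231 | 5.5 | 0.0389 | 5.5 | 0.1093 |
| 9.4 | 0.1032 | 9.4 | 0.1739 | 9.4 | 0.0575 | 9.4 | 0.1480 |
| 16 | 0.1355 | 16 | 0.2271 | 16 | 0.0790 | 16 | 0.1810 |
| 27 | 0.1623 | 27 | 0.2714 | 27 | 0.1003 | 27 | 0.2042 |
| 47 | 0.1778 | 47 | 0.2982 | 47 | 0.1168 | 47 | 0.2145 |

(standard deviation of a reading: 9 × 10⁻⁴ M)

- Overall: starting material + coupling partner -> target, with catalyst as catalyst.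
- Constant volume, constant temperature.
- Bound and free are read together.
- An order is taken over about fifteen percent of the charge, up and down.
- A share of target counts the target that was charged too.

- reaction order in [catalyst] at the outset, round the charge of the south-east run, defined at two percent of the starting material turned into target
- reaction order in [starting material] at the outset, round the charge of the south-east run, defined at two percent of the starting material turned into target (one fixed amount of target, the same in the runs compared)
- target in the east run at 47 h, as a share of the starting material charged

I went through the run in slow motion. In the first instants the south-east flask was still nearly its charge, with 9.77% turned at 1.9 h. Twice the catalyst in the north run gave 1.63 times the target at that reading, less than the charge ratio. Twice the starting material in the north-west run gave 1.76 times, also less.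

By 9.4 h the south-east flask stood at 34.4% and was slowing. The middle gave the test. The north-west flask held 0.1739 M of target at 9.4 h, and the south-east flask held 0.1623 M at 27 h, which is about the same amount. Yet the north-west flask's next interval gained 10.4 times as fast, while its starting material, reckoned by subtraction, stood at 3.09 times the south-east amount, a smaller factor. I therefore took the brake to run with the clock and not with the target, as a side loss of starting material.

At the end of a run, then, I froze the split. My carried quantity is the leak ratio, a selectivity factor: starting material not turned into target per unit turned into target, which in the south-east run at 47 h was 0.687. The east flask has the south-east charge plus target worth 30.0% of the starting material. If charged target leaves the split alone, the flask makes the same 59.3%, and I reckoned 89.3%.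

The forecast differed. It gave 79% (range 72% to 87%), below my figure, on the ground that the apparent decay ran “faster where more target has accumulated”. For the orders it gave 0.8 in catalyst (range 0.7 to 0.92) and 0.85 in starting material (range 0.72 to 0.98).

    catalyst + starting material ⇌ catalyst-substrate complex, settled at all times (0.8030 M⁻¹)
    catalyst-substrate complex + coupling partner → target + catalyst (24.26 M⁻¹ h⁻¹)
    starting material + coupling partner → target (0.03442 M⁻¹ h⁻¹)
    starting material → decomposed substrate (0.03114 h⁻¹)

The east run gave 89.5%, with orders of 0.74 in catalyst and 0.89 in starting material. Starting material also went to decomposed substrate, with a rate constant of 0.0311 h⁻¹, a step in which target takes no part. With the charged target taken off, the east run's leak ratio was 0.681, against 0.687 in the south-east run. In the north run, the rate ratio of 1.7 over the south-east run divides the leak ratio to 0.396, which gives a share of 71.6%, and the reading at 47 h was 71.5%.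

The numbers in the tables were generated by integration with made-up constants, and the scatter is random.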